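**Retrosynthetic overview**
1. The γ-lactone and the C8 isobutyrate come last, from a ten-membered β-hydroxy enone by Evans–Tishchenko reduction (sets C6, delivers the isobutyryl group) and lactonisation.
2. The ten-membered ring comes from a 5→10 ring expansion: β-scission of the ring-fusion bond of a cyclopentenol/cycloheptene bicycle (tertiary alkoxy radical, allyl-radical termination).
3. The bicycle is built from 3-methylcyclopentenone (brings the Z C4=C5 and C15), a zinc Barbier allylation (C6–C7, sets C7) and a ring-closing metathesis (seven-membered ring, fixes the Z C1=C10).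
4. The chain comes from (S)-glyceraldehyde acetonide (C8), a Felkin vinyl addition plus Mitsunobu inversion (C9, installs the hydroxyisobutyrate), and a Baylis–Hillman-type bromide.
5. Ring order: cyclopentene (purchased) → cycloheptene (RCM) → cyclodecadiene (ring expansion) → lactone.

Assumption: locants C1–C15 in the explanations are germacrane numbers of the target; the two stereocentres of the cyclopentene unit in 20, 22 and 23 are destroyed in step 13, so they are carried as a mixture and drawn without configuration.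
Abbreviations: TBDPS = tert-butyl(diphenyl)silyl, TBS = tert-butyl(dimethyl)silyl, TES = triethylsilyl.

**Route**

Step 1
Reactants: 1 2-bromoprop-2-en-1-ol
Product: 2 [(2-bromoprop-2-en-1-yl)oxy](tert-butyl)diphenylsilane
Conditions: TBDPSCl, imidazole, DMF, 0 °C → rt
Reagents that add atoms: tert-butyl(chloro)diphenylsilane, CC(C)(C)[Si](Cl)(c1ccccc1)c1ccccc1
Why: Imidazole-promoted O-silylation gives a primary silyl ether (future C14–O) that survives t-BuLi, aqueous acid, Swern and Ru/Zn conditions; no stereocentre is involved.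

Step 2
Reactants: 3 2-hydroxy-2-methylpropanoic acid
Product: 5 2-(TBS-oxy)-2-methylpropanoic acid, via bis-TBS derivative 4 (not isolated)
Conditions: TBSOTf (2.2 equiv), 2,6-lutidine, CH2Cl2, 0 °C → rt; then K2CO3 (cat.), MeOH/H2O, rt, pH 4 work-up
Reagents that add atoms: tert-butyldimethylsilyl trifluoromethanesulfonate, CC(C)(C)[Si](C)(C)OS(=O)(=O)C(F)(F)F
Why: Exhaustive silylation followed by selective solvolysis of the labile silyl ester leaves the hindered tertiary silyl ether, so the tertiary OH cannot compete as an O–H donor in step 13.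

Step 3
Reactants: 2 [(2-bromoprop-2-en-1-yl)oxy](tert-butyl)diphenylsilane; 6 (4S)-2,2-dimethyl-1,3-dioxolane-4-carbaldehyde
Product: 8 (1R)-2-[(TBDPS-oxy)methyl]-1-[(4S)-2,2-dimethyl-1,3-dioxolan-4-yl]prop-2-en-1-ol, via vinyllithium 7 (not isolated)
Conditions: t-BuLi (2.0 equiv), Et2O, −78 °C; then 6, −78 °C; H2O; anti isomer separated (expected about 4:1)
Reagents that add atoms: none
Why: Br/Li exchange and Felkin–Anh 1,2-addition to the α-alkoxy aldehyde give the anti (erythro) carbinol, which sets C9 with the configuration opposite to that needed; C8 comes from 6.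

Step 4
Reactants: 8 (1R)-2-[(TBDPS-oxy)methyl]-1-[(4S)-2,2-dimethyl-1,3-dioxolan-4-yl]prop-2-en-1-ol; 5 2-(TBS-oxy)-2-methylpropanoic acid
Product: 9 (1S)-2-[(TBDPS-oxy)methyl]-1-[(4S)-2,2-dimethyl-1,3-dioxolan-4-yl]prop-2-en-1-yl 2-(TBS-oxy)-2-methylpropanoate
Conditions: PPh3, DIAD, THF, 0 °C → rt
Reagents that add atoms: none
Why: Mitsunobu esterification (SN2 on the alkoxyphosphonium ion) inverts C9 to the required 8,9-threo relationship and installs the C9 acyl group in the same operation.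

Step 5
Reactants: 9 (1S)-2-[(TBDPS-oxy)methyl]-1-[(4S)-2,2-dimethyl-1,3-dioxolan-4-yl]prop-2-en-1-yl 2-(TBS-oxy)-2-methylpropanoate
Product: 10 (2S,3S)-4-[(TBDPS-oxy)methyl]-1,2-dihydroxypent-4-en-3-yl 2-(TBS-oxy)-2-methylpropanoate
Conditions: AcOH/H2O (4:1), 40 °C
Reagents that add atoms: none
Why: Mild acidic acetonide hydrolysis leaves the TBDPS ether, the tertiary TBS ether and the hindered ester intact; stereocentres are untouched.

Step 6
Reactants: 10 (2S,3S)-4-[(TBDPS-oxy)methyl]-1,2-dihydroxypent-4-en-3-yl 2-(TBS-oxy)-2-methylpropanoate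
Product: 11 (2S,3S)-4-[(TBDPS-oxy)methyl]-1,2-bis(TES-oxy)pent-4-en-3-yl 2-(TBS-oxy)-2-methylpropanoate
Conditions: TESCl (2.4 equiv), imidazole, DMAP (cat.), CH2Cl2, 0 °C
Reagents that add atoms: chlorotriethylsilane, CC[Si](Cl)(CC)CC
Why: Bis-silylation protects the C8 hydroxyl and sets up the primary TES ether for direct oxidation in step 7.

Step 7
Reactants: 11 (2S,3S)-4-[(TBDPS-oxy)methyl]-1,2-bis(TES-oxy)pent-4-en-3-yl 2-(TBS-oxy)-2-methylpropanoate
Product: 12 (2R,3S)-4-[(TBDPS-oxy)methyl]-1-oxo-2-(TES-oxy)pent-4-en-3-yl 2-(TBS-oxy)-2-methylpropanoate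
Conditions: (COCl)2, DMSO, CH2Cl2, −78 → −30 °C; then i-Pr2NEt, −78 → 0 °C
Reagents that add atoms: none
Why: Swern conditions oxidise a primary TES ether directly to the aldehyde while secondary TES, TBS and TBDPS ethers survive; Hünig's base at low temperature avoids C8 epimerisation and β-elimination of the C9 ester (the descriptor at C8 changes only through CIP priorities).

Step 8
Reactants: 12 (2R,3S)-4-[(TBDPS-oxy)methyl]-1-oxo-2-(TES-oxy)pent-4-en-3-yl 2-(TBS-oxy)-2-methylpropanoate; 13 methyl prop-2-ynoate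
Product: 15 methyl (4S,5S)-3-hydroxy-2-methylidene-5-{[2-(TBS-oxy)-2-methylpropanoyl]oxy}-6-[(TBDPS-oxy)methyl]-4-(TES-oxy)hept-6-enoate (both C3 epimers), via vinylalane 14 (not isolated)
Conditions: 13, DIBAL-H, NMO, THF, 0 °C, 1 h; then 12, 0 °C → rt; aq. Rochelle salt
Reagents that add atoms: none
Why: Vinylalumination (hydroalumination of the propiolate, then addition of the α-alanyl acrylate to the aldehyde) is an amine-free Baylis–Hillman surrogate, so the base-sensitive α-silyloxy-β-acyloxy aldehyde is not epimerised; the new carbinol is removed in step 9.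

Step 9
Reactants: 15 methyl (4S,5S)-3-hydroxy-2-methylidene-5-{[2-(TBS-oxy)-2-methylpropanoyl]oxy}-6-[(TBDPS-oxy)methyl]-4-(TES-oxy)hept-6-enoate
Product: 16 methyl (2Z,4S,5S)-2-(bromomethyl)-5-{[2-(TBS-oxy)-2-methylpropanoyl]oxy}-6-[(TBDPS-oxy)methyl]-4-(TES-oxy)hepta-2,6-dienoate
Conditions: NBS, Me2S, CH2Cl2, 0 °C → rt
Reagents that add atoms: N-bromosuccinimide, O=C1CCC(=O)N1Br
Why: Corey–Kim-type activation of the Baylis–Hillman alcohol followed by SN2′ bromide delivery gives the (Z)-2-(bromomethyl)enoate, the standard precursor of 2-(alkoxycarbonyl)allyl metals.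

Step 10
Reactants: 17 3-methylcyclopent-2-en-1-one; 18 bromoethene
Product: 20 5-ethenyl-3-methylcyclopent-2-en-1-one (racemic), via lithium dienolate 19 (not isolated)
Conditions: LiHMDS, THF, −78 °C; then 18, Pd2(dba)3 (2 mol %), t-Bu3P·HBF4 (8 mol %), −78 °C → rt; used cold without storage
Reagents that add atoms: none
Why: Pd-catalysed α-alkenylation of the kinetic (α′) ketone enolate with a vinyl bromide gives the β,γ-unsaturated ketone; its stereocentre (C2) is sacrificial.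

Step 11
Reactants: 16 methyl (2Z,4S,5S)-2-(bromomethyl)-5-{[2-(TBS-oxy)-2-methylpropanoyl]oxy}-6-[(TBDPS-oxy)methyl]-4-(TES-oxy)hepta-2,6-dienoate; 20 5-ethenyl-3-methylcyclopent-2-en-1-one
Product: 22 methyl (3R,4S,5S)-3-(5-ethenyl-1-hydroxy-3-methylcyclopent-2-en-1-yl)-2-methylidene-5-{[2-(TBS-oxy)-2-methylpropanoyl]oxy}-6-[(TBDPS-oxy)methyl]-4-(TES-oxy)hept-6-enoate, via allylzinc bromide 21 (not isolated)
Conditions: Zn dust, THF/sat. aq. NH4Cl (1:1), 0 °C → rt; 20 (2.5 equiv)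
Reagents that add atoms: none
Why: Aqueous Barbier (SE2′) allylation of the ketone forms C6–C7 and the α-methylene ester, and the buffered medium keeps the open hydroxy ester. C7 is set by Felkin-type attack of the ketone anti to the bulky C9-bearing branch, with the C8–H eclipsing the alkene (allylic strain) — a steric model, flagged as a risk below. The allyl unit is expected to add trans to the ring vinyl group.

Step 12
Reactants: 22 methyl (3R,4S,5S)-3-(5-ethenyl-1-hydroxy-3-methylcyclopent-2-en-1-yl)-2-methylidene-5-{[2-(TBS-oxy)-2-methylpropanoyl]oxy}-6-[(TBDPS-oxy)methyl]-4-(TES-oxy)hept-6-enoate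
Product: 23 methyl 2-[(4R,5S,6S)-3a-hydroxy-2-methyl-6-{[2-(TBS-oxy)-2-methylpropanoyl]oxy}-7-[(TBDPS-oxy)methyl]-5-(TES-oxy)-1,3a,4,5,6,8a-hexahydroazulen-4-yl]prop-2-enoate (3a/8a trans-fused)
Conditions: Grubbs II (10 mol %), toluene (2 mM), 80 °C
Reagents that add atoms: none
Why: Ring-closing metathesis of the ring vinyl group with the 1,1-disubstituted C10 alkene closes the cycloheptene, which forces the C1=C10 bond cis; the competing five-ring closure onto the acrylate would need a trans-fused bicyclo[3.3.0]octene because the vinyl group and the C7 chain are trans.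

Step 13
Reactants: 23 methyl 2-[(4R,5S,6S)-3a-hydroxy-2-methyl-6-{[2-(TBS-oxy)-2-methylpropanoyl]oxy}-7-[(TBDPS-oxy)methyl]-5-(TES-oxy)-1,3a,4,5,6,8a-hexahydroazulen-4-yl]prop-2-enoate
Product: 24 methyl 2-[(1R,2S,3S,4Z,8Z)-8-methyl-10-oxo-3-{[2-(TBS-oxy)-2-methylpropanoyl]oxy}-4-[(TBDPS-oxy)methyl]-2-(TES-oxy)cyclodeca-4,8-dien-1-yl]prop-2-enoate
Conditions: [Ir(dF(CF3)ppy)2(5,5′-d(CF3)bpy)]PF6 (2 mol %), Bu4P+ (MeO)2PO2− (20 mol %), 2,4,6-triisopropylbenzenethiol (30 mol %), PhCF3 (5 mM), blue LEDs, 25 °C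
Reagents that add atoms: none
Why: Proposed new method: a redox-neutral 5→10 ring expansion of a fused tertiary allylic alcohol. Phosphate-assisted proton-coupled electron transfer to the excited Ir(III) catalyst gives the C6 alkoxy radical. β-Scission of the ring-fusion bond C6–C2 is favoured over C6–C7 because it forms the Z-enone and the more substituted allyl radical (C2–C1–C10). The bulky thiol then transfers H to the less hindered C2 terminus faster than the allyl radical can rotate, so the ring-imposed Z geometry of C1=C10 and the C7–C9 stereocentres are kept, and Ir(II) reduces the thiyl radical to close the cycle. The closest known reactions are the photocatalytic PCET ring-opening of monocyclic cycloalkanols with thiol hydrogen-atom transfer and stoichiometric alkoxy-radical (hypoiodite) fragmentations of bicyclic carbinols.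

Step 14
Reactants: 24 methyl 2-[(1R,2S,3S,4Z,8Z)-8-methyl-10-oxo-3-{[2-(TBS-oxy)-2-methylpropanoyl]oxy}-4-[(TBDPS-oxy)methyl]-2-(TES-oxy)cyclodeca-4,8-dien-1-yl]prop-2-enoate
Product: 25 methyl 2-[(1R,2S,3S,4Z,8Z)-2-hydroxy-4-(hydroxymethyl)-3-[(2-hydroxy-2-methylpropanoyl)oxy]-8-methyl-10-oxocyclodeca-4,8-dien-1-yl]prop-2-enoate
Conditions: HF·pyridine, THF/pyridine, 0 °C → rt
Reagents that add atoms: none
Why: Buffered acidic fluoride removes all three silyl ethers without the base that would cause acyl migration, retro-aldol cleavage or C7 epimerisation of the β-hydroxy ketone.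

Step 15
Reactants: 25 methyl 2-[(1R,2S,3S,4Z,8Z)-2-hydroxy-4-(hydroxymethyl)-3-[(2-hydroxy-2-methylpropanoyl)oxy]-8-methyl-10-oxocyclodeca-4,8-dien-1-yl]prop-2-enoate; 26 2-methylpropanal
Product: 28 (3aS,4S,5S,6Z,10Z,11aR)-6-(hydroxymethyl)-10-methyl-3-methylidene-4-[(2-methylpropanoyl)oxy]-2-oxo-2,3,3a,4,5,8,9,11a-octahydrocyclodeca[b]furan-5-yl 2-hydroxy-2-methylpropanoate, via hydroxy ester 27 (not isolated)
Conditions: SmI2 (0.3 equiv, premixed with 26), 26 (6 equiv), THF, −10 °C; then CSA (cat.), CH2Cl2, rt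
Reagents that add atoms: none
Why: Evans–Tishchenko reduction: the samarium-bound hemiacetal of the C8 hydroxyl delivers hydride intramolecularly to the C6 ketone, giving the 1,3-anti alcohol (6R) and leaving the isobutyryl group on O8; the C6 hydroxyl then closes the trans-fused α-methylene γ-lactone with loss of methanol.

**Compound list**
1 | 2-bromoprop-2-en-1-ol | C=C(Br)CO | starting material
2 | [(2-bromoprop-2-en-1-yl)oxy](tert-butyl)diphenylsilane | C=C(Br)CO[Si](c1ccccc1)(c1ccccc1)C(C)(C)C | intermediate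
3 | 2-hydroxy-2-methylpropanoic acid | CC(C)(O)C(=O)O | starting material
4 | tert-butyldimethylsilyl 2-(TBS-oxy)-2-methylpropanoate | CC(C)(O[Si](C)(C)C(C)(C)C)C(=O)O[Si](C)(C)C(C)(C)C | intermediate
5 | 2-(TBS-oxy)-2-methylpropanoic acid | CC(C)(O[Si](C)(C)C(C)(C)C)C(=O)O | intermediate
6 | (4S)-2,2-dimethyl-1,3-dioxolane-4-carbaldehyde | O=C[C@H]1OC(C)(C)OC1 | starting material
7 | [3-(TBDPS-oxy)prop-1-en-2-yl]lithium | [Li]C(=C)CO[Si](c1ccccc1)(c1ccccc1)C(C)(C)C | intermediate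
8 | (1R)-2-[(TBDPS-oxy)methyl]-1-[(4S)-2,2-dimethyl-1,3-dioxolan-4-yl]prop-2-en-1-ol | C=C(CO[Si](c1ccccc1)(c1ccccc1)C(C)(C)C)[C@@H](O)[C@H]1OC(C)(C)OC1 | intermediate
9 | (1S)-2-[(TBDPS-oxy)methyl]-1-[(4S)-2,2-dimethyl-1,3-dioxolan-4-yl]prop-2-en-1-yl 2-(TBS-oxy)-2-methylpropanoate | C=C(CO[Si](c1ccccc1)(c1ccccc1)C(C)(C)C)[C@H](OC(=O)C(C)(C)O[Si](C)(C)C(C)(C)C)[C@H]1OC(C)(C)OC1 | intermediate
10 | (2S,3S)-4-[(TBDPS-oxy)methyl]-1,2-dihydroxypent-4-en-3-yl 2-(TBS-oxy)-2-methylpropanoate | C=C(CO[Si](c1ccccc1)(c1ccccc1)C(C)(C)C)[C@H](OC(=O)C(C)(C)O[Si](C)(C)C(C)(C)C)[C@@H](O)CO | intermediate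
11 | (2S,3S)-4-[(TBDPS-oxy)methyl]-1,2-bis(TES-oxy)pent-4-en-3-yl 2-(TBS-oxy)-2-methylpropanoate | C=C(CO[Si](c1ccccc1)(c1ccccc1)C(C)(C)C)[C@H](OC(=O)C(C)(C)O[Si](C)(C)C(C)(C)C)[C@@H](O[Si](CC)(CC)CC)CO[Si](CC)(CC)CC | intermediate
12 | (2R,3S)-4-[(TBDPS-oxy)methyl]-1-oxo-2-(TES-oxy)pent-4-en-3-yl 2-(TBS-oxy)-2-methylpropanoate | C=C(CO[Si](c1ccccc1)(c1ccccc1)C(C)(C)C)[C@H](OC(=O)C(C)(C)O[Si](C)(C)C(C)(C)C)[C@@H](O[Si](CC)(CC)CC)C=O | intermediate
13 | methyl prop-2-ynoate | C#CC(=O)OC | starting material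
14 | [1-(methoxycarbonyl)ethenyl]bis(2-methylpropyl)aluminium | C=C(C(=O)OC)[Al](CC(C)C)CC(C)C | intermediate
15 | methyl (4S,5S)-3-hydroxy-2-methylidene-5-{[2-(TBS-oxy)-2-methylpropanoyl]oxy}-6-[(TBDPS-oxy)methyl]-4-(TES-oxy)hept-6-enoate (C3 epimers) | C=C(CO[Si](c1ccccc1)(c1ccccc1)C(C)(C)C)[C@H](OC(=O)C(C)(C)O[Si](C)(C)C(C)(C)C)[C@@H](O[Si](CC)(CC)CC)C(O)C(=C)C(=O)OC | intermediate
16 | methyl (2Z,4S,5S)-2-(bromomethyl)-5-{[2-(TBS-oxy)-2-methylpropanoyl]oxy}-6-[(TBDPS-oxy)methyl]-4-(TES-oxy)hepta-2,6-dienoate | C=C(CO[Si](c1ccccc1)(c1ccccc1)C(C)(C)C)[C@H](OC(=O)C(C)(C)O[Si](C)(C)C(C)(C)C)[C@@H](O[Si](CC)(CC)CC)/C=C(/C(=O)OC)CBr | intermediate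
17 | 3-methylcyclopent-2-en-1-one | CC1=CC(=O)CC1 | starting material
18 | bromoethene | C=CBr | starting material
19 | lithium 4-methylcyclopenta-1,4-dien-1-olate | [Li+].CC1=CC([O-])=CC1 | intermediate
20 | 5-ethenyl-3-methylcyclopent-2-en-1-one (racemic) | C=CC1CC(C)=CC1=O | intermediate
21 | allylzinc bromide from 16 (CH2Br replaced by CH2ZnBr) | C=C(CO[Si](c1ccccc1)(c1ccccc1)C(C)(C)C)[C@H](OC(=O)C(C)(C)O[Si](C)(C)C(C)(C)C)[C@@H](O[Si](CC)(CC)CC)/C=C(/C(=O)OC)C[Zn]Br | intermediate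
22 | methyl (3R,4S,5S)-3-(5-ethenyl-1-hydroxy-3-methylcyclopent-2-en-1-yl)-2-methylidene-5-{[2-(TBS-oxy)-2-methylpropanoyl]oxy}-6-[(TBDPS-oxy)methyl]-4-(TES-oxy)hept-6-enoate | C=CC1CC(C)=CC1(O)[C@H](C(=C)C(=O)OC)[C@H](O[Si](CC)(CC)CC)[C@@H](OC(=O)C(C)(C)O[Si](C)(C)C(C)(C)C)C(=C)CO[Si](c1ccccc1)(c1ccccc1)C(C)(C)C | intermediate
23 | methyl 2-[(4R,5S,6S)-3a-hydroxy-2-methyl-6-{[2-(TBS-oxy)-2-methylpropanoyl]oxy}-7-[(TBDPS-oxy)methyl]-5-(TES-oxy)-1,3a,4,5,6,8a-hexahydroazulen-4-yl]prop-2-enoate | COC(=O)C(=C)[C@@H]1[C@H](O[Si](CC)(CC)CC)[C@@H](OC(=O)C(C)(C)O[Si](C)(C)C(C)(C)C)C(CO[Si](c2ccccc2)(c2ccccc2)C(C)(C)C)=CC2CC(C)=CC12O | intermediate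
24 | methyl 2-[(1R,2S,3S,4Z,8Z)-8-methyl-10-oxo-3-{[2-(TBS-oxy)-2-methylpropanoyl]oxy}-4-[(TBDPS-oxy)methyl]-2-(TES-oxy)cyclodeca-4,8-dien-1-yl]prop-2-enoate | O=C1/C=C(/C)CC/C=C(/CO[Si](c2ccccc2)(c2ccccc2)C(C)(C)C)[C@H](OC(=O)C(C)(C)O[Si](C)(C)C(C)(C)C)[C@@H](O[Si](CC)(CC)CC)[C@H]1C(=C)C(=O)OC | intermediate
25 | methyl 2-[(1R,2S,3S,4Z,8Z)-2-hydroxy-4-(hydroxymethyl)-3-[(2-hydroxy-2-methylpropanoyl)oxy]-8-methyl-10-oxocyclodeca-4,8-dien-1-yl]prop-2-enoate | O=C1/C=C(/C)CC/C=C(/CO)[C@H](OC(=O)C(C)(C)O)[C@@H](O)[C@H]1C(=C)C(=O)OC | intermediate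
26 | 2-methylpropanal | CC(C)C=O | starting material
27 | methyl 2-[(1S,2S,3S,4Z,8Z,10R)-10-hydroxy-4-(hydroxymethyl)-3-[(2-hydroxy-2-methylpropanoyl)oxy]-8-methyl-2-[(2-methylpropanoyl)oxy]cyclodeca-4,8-dien-1-yl]prop-2-enoate | O[C@@H]1/C=C(/C)CC/C=C(/CO)[C@H](OC(=O)C(C)(C)O)[C@@H](OC(=O)C(C)C)[C@H]1C(=C)C(=O)OC | intermediate
28 | (3aS,4S,5S,6Z,10Z,11aR)-6-(hydroxymethyl)-10-methyl-3-methylidene-4-[(2-methylpropanoyl)oxy]-2-oxo-2,3,3a,4,5,8,9,11a-octahydrocyclodeca[b]furan-5-yl 2-hydroxy-2-methylpropanoate (CNP0220567.2) | C=C1C(=O)O[C@@H]2/C=C(/C)CC/C=C(/CO)[C@H](OC(=O)C(C)(C)O)[C@@H](OC(=O)C(C)C)[C@@H]12 | target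

**Step count**
Total: 15 steps. Longest linear sequence: 13 steps (1, 3, 4, 5, 6, 7, 8, 9, 11, 12, 13, 14, 15).

**Three steps most likely to fail, with fallbacks**

Step 13 (the proposed new ring expansion). Risks are scission of C6–C7 instead of C6–C2, transannular addition of the allyl radical to the acrylate, and H delivery to C10. The fallback uses known chemistry and sets out from 23: a Suárez hypoiodite fragmentation (PhI(OAc)2, I2, CH2Cl2, visible light) generates the same alkoxy radical stoichiometrically and traps the ring-opened allyl radical with iodine, giving the ten-membered allylic iodide methyl 2-[(1R,2S,3S,4Z,8Z)-6-iodo-8-methyl-10-oxo-3-{[2-(TBS-oxy)-2-methylpropanoyl]oxy}-4-[(TBDPS-oxy)methyl]-2-(TES-oxy)cyclodeca-4,8-dien-1-yl]prop-2-enoate F5. Tin hydride deiodination (Bu3SnH, Et3B/air, toluene, 0 °C) then replaces iodine by hydrogen at C2, and the sequence comes back to the route at 24.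

Step 11 (Barbier allylation of a hindered ketone, with C7 set by 1,2-induction). The fallback sets out from 15 and 20 and replaces the preformed allylic bromide and zinc by catalytic π-allyl umpolung. Alcohol 15 is acetylated (Ac2O, DMAP, pyridine) to the Baylis–Hillman acetate methyl (4R,5S)-3-acetoxy-2-methylidene-5-{[2-(TBS-oxy)-2-methylpropanoyl]oxy}-6-[(TBDPS-oxy)methyl]-4-(TES-oxy)hept-6-enoate F1. Pd(PPh3)4 (5 mol %) and InI in THF/H2O convert F1 through a π-allylpalladium into an allylindium species that adds to 20, and the sequence comes back at 22. If C7 forms with the wrong configuration, the same fallback can be run with the C8 hydroxyl free so that indium chelation reverses the facial bias.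

Step 12 (RCM of a hindered 1,1-disubstituted alkene next to a free acrylate). The fallback sets out from 22. The tertiary alcohol is first closed onto the ester (CSA, CH2Cl2) to the spiro α-methylene lactone (3R)-3-{(1S,2S)-2-{[2-(TBS-oxy)-2-methylpropanoyl]oxy}-3-[(TBDPS-oxy)methyl]-1-(TES-oxy)but-3-en-1-yl}-9-ethenyl-7-methyl-4-methylidene-2-oxaspiro[4.4]non-6-en-1-one F2 (named as drawn in the block), in which metathesis at the lactone methylene is excluded by Bredt's rule. RCM (Grubbs II, toluene, 80 °C) then gives the tricyclic lactone F3 (the C6–O12 lactone of 23). Saponification of the lactone (LiOH, THF/H2O, 0 °C) gives the hydroxy acid 2-[(4R,5S,6S)-3a-hydroxy-2-methyl-6-{[2-(TBS-oxy)-2-methylpropanoyl]oxy}-7-[(TBDPS-oxy)methyl]-5-(TES-oxy)-1,3a,4,5,6,8a-hexahydroazulen-4-yl]prop-2-enoic acid F4, and neutral methylation (TMSCHN2, MeOH/toluene) comes back to the route at 23.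

Further compounds
F1 | step 11 | methyl (4R,5S)-3-acetoxy-2-methylidene-5-{[2-(TBS-oxy)-2-methylpropanoyl]oxy}-6-[(TBDPS-oxy)methyl]-4-(TES-oxy)hept-6-enoate | C=C(CO[Si](c1ccccc1)(c1ccccc1)C(C)(C)C)[C@H](OC(=O)C(C)(C)O[Si](C)(C)C(C)(C)C)[C@@H](O[Si](CC)(CC)CC)C(OC(C)=O)C(=C)C(=O)OC
F2 | step 12 | spiro α-methylene γ-lactone of 22 (C6–O closed onto C12) | C=CC1CC(C)=CC12OC(=O)C(=C)[C@@H]2[C@H](O[Si](CC)(CC)CC)[C@@H](OC(=O)C(C)(C)O[Si](C)(C)C(C)(C)C)C(=C)CO[Si](c1ccccc1)(c1ccccc1)C(C)(C)C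
F3 | step 12 | tricyclic lactone of 23 (cyclopentene, cycloheptene and spiro-fused α-methylene γ-lactone) | C=C1C(=O)OC23C=C(C)CC2C=C(CO[Si](c2ccccc2)(c2ccccc2)C(C)(C)C)[C@H](OC(=O)C(C)(C)O[Si](C)(C)C(C)(C)C)[C@@H](O[Si](CC)(CC)CC)[C@@H]13
F4 | step 12 | 2-[(4R,5S,6S)-3a-hydroxy-2-methyl-6-{[2-(TBS-oxy)-2-methylpropanoyl]oxy}-7-[(TBDPS-oxy)methyl]-5-(TES-oxy)-1,3a,4,5,6,8a-hexahydroazulen-4-yl]prop-2-enoic acid | OC(=O)C(=C)[C@@H]1[C@H](O[Si](CC)(CC)CC)[C@@H](OC(=O)C(C)(C)O[Si](C)(C)C(C)(C)C)C(CO[Si](c2ccccc2)(c2ccccc2)C(C)(C)C)=CC2CC(C)=CC12O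
F5 | step 13 | methyl 2-[(1R,2S,3S,4Z,8Z)-6-iodo-8-methyl-10-oxo-3-{[2-(TBS-oxy)-2-methylpropanoyl]oxy}-4-[(TBDPS-oxy)methyl]-2-(TES-oxy)cyclodeca-4,8-dien-1-yl]prop-2-enoate | O=C1/C=C(/C)CC(I)/C=C(/CO[Si](c2ccccc2)(c2ccccc2)C(C)(C)C)[C@H](OC(=O)C(C)(C)O[Si](C)(C)C(C)(C)C)[C@@H](O[Si](CC)(CC)CC)[C@H]1C(=C)C(=O)OC
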